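The route rests on cutting the C5–C6 bond of the trihydroxylated cyclohexane ring (C1–C6): the tertiary C5 carbinol and the neighbouring C6 carbinol are read as an α-hydroxy ketone. A chiral triazolylidene turns the non-enolisable C6 aldehyde, which sits on the C1 gem-dimethyl carbon, into an acyl-anion equivalent that adds to the C5 methyl ketone; one operation forms C5–C6, closes the ring and sets C5 cis to the C3 silyloxy group. The precursor is the open-chain (S)-4-silyloxy-2,2-dimethyl-6-oxoheptanal, both carbonyls being released together by ozonolysis of a diene. Acetylide addition to the bridged ketone and two Wittig unions around a C10 dialdehyde finish the carotenoid.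

Key step: step 5

Remark: (R)-α-ionone (17) is taken as a purchasable single enantiomer, and the triazolium antipode named in step 5 is the one assumed to give the cis ketol; its mirror image, equally available, is used if a trial run shows the opposite sense.

Step 1
Reactants: 1 methyl 3,3-dimethylpent-4-enoate
Product: 2 3,3-dimethylpent-4-enal
Conditions: i-Bu2AlH (1.05 equiv), CH2Cl2, −78 °C; aq. KNaC4H4O6
Reagents that add atoms: none
Why: Partial hydride reduction of an ester, which stops at the aluminium hemiacetal at −78 °C and gives the aldehyde on work-up; the vinyl group (the later C6 aldehyde) is inert.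

Step 2
Reactants: 2 3,3-dimethylpent-4-enal; 3 tributyl(2-methylprop-2-en-1-yl)stannane
Product: 4 (4R)-2,6,6-trimethylocta-1,7-dien-4-ol
Conditions: (R)-BINOL (10 mol%), Ti(OiPr)4 (10 mol%), 4 Å MS, CH2Cl2, −20 °C; aq. NaHCO3
Reagents that add atoms: none
Why: Keck asymmetric allylation with a methallylstannane should work on this α-unbranched aldehyde, the (R)-BINOL–titanium Lewis acid directing attack to the Re face and so setting the carbinol centre (the later C3) as (R).

Step 3
Reactants: 4 (4R)-2,6,6-trimethylocta-1,7-dien-4-ol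
Product: 5 (4R)-4-(tert-butyldimethylsilyloxy)-2,6,6-trimethylocta-1,7-diene
Conditions: TBSCl, imidazole, DMF, rt
Reagents that add atoms: tert-butyldimethylsilyl chloride, CC(C)(C)[Si](C)(C)Cl
Why: Standard silylation of a secondary alcohol; the TBS ether survives ozone and the mildly basic carbene step.

Step 4
Reactants: 5 (4R)-4-(tert-butyldimethylsilyloxy)-2,6,6-trimethylocta-1,7-diene
Product: 7 (4S)-4-(tert-butyldimethylsilyloxy)-2,2-dimethyl-6-oxoheptanal, via bis-ozonide 6 (not isolated)
Conditions: O3, CH2Cl2, −78 °C; then PPh3, −78 °C → rt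
Reagents that add atoms: ozone, [O-][O+]=O
Why: Ozonolysis with reductive work-up cleaves the vinyl group to the C6 aldehyde and the isopropenyl group to the C5 methyl ketone in one operation, so no acetal has to be hydrolysed beside the β-silyloxy ketone (the descriptor changes from R to S through the priority rules only).

Step 5
Reactants: 7 (4S)-4-(tert-butyldimethylsilyloxy)-2,2-dimethyl-6-oxoheptanal
Product: 8 (4S,6S)-4-(tert-butyldimethylsilyloxy)-6-hydroxy-2,2,6-trimethylcyclohexan-1-one (O3 and O5 cis, carotenoid numbering)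
Conditions: (5aS,10bR)-2-(pentafluorophenyl)-5a,10b-dihydro-4H,6H-indeno[2,1-b][1,2,4]triazolo[4,3-d][1,4]oxazin-2-ium tetrafluoroborate (20 mol%), Et3N (20 mol%), toluene (0.05 M), 40 °C
Reagents that add atoms: none
Why: The carbene adds to the C6 aldehyde, proton transfer gives the enaminol (Breslow intermediate), whose C6 attacks the C5 ketone, and collapse of the adduct returns the carbene and the C6 ketone. The closest known reaction type is the triazolylidene-catalysed intramolecular crossed aldehyde–ketone benzoin reaction that gives six-membered tertiary α-ketols. The cyclohexane ring closes in the 6-exo-trig mode, the ketone C=O lying outside the new ring. The C5 configuration is controlled by the chiral carbene: the indane wall leaves one face of the enaminol open and the hydrogen bond from its OH to the ketone oxygen fixes which ketone face is met, so that the tertiary hydroxyl forms cis to the C3 silyloxy group. The step needs chemoselectivity (aldehyde as donor, ketone as acceptor) and must outrun ketone-enolate aldol and β-elimination of the C3 silyloxy group; the substrate secures the first because its aldehyde has no α-hydrogen and is the only carbonyl able to form the acyl-anion equivalent, and the acidic N-C6F5 azolium with only a catalytic tertiary amine keeps the enolate concentration low. The α-quaternary aldehyde reacts slowly, which is answered by mild heating, and any C5 epimer is purged in step 7.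

Step 6
Reactants: 8 (4S,6S)-4-(tert-butyldimethylsilyloxy)-6-hydroxy-2,2,6-trimethylcyclohexan-1-one
Product: 9 (4S,6S)-4,6-dihydroxy-2,2,6-trimethylcyclohexan-1-one
Conditions: 48% aq. HF, MeCN, 0 °C → rt
Reagents that add atoms: none
Why: Acidic fluoride cleavage of a secondary silyl ether, under which the tertiary α-ketol should undergo neither retro-benzoin nor α-ketol rearrangement.

Step 7
Reactants: 9 (4S,6S)-4,6-dihydroxy-2,2,6-trimethylcyclohexan-1-one
Product: 10 (1S,5S)-3,3-di-tert-butyl-5,7,7-trimethyl-2,4-dioxa-3-silabicyclo[3.3.1]nonan-6-one (the O3,O5-di-tert-butylsilylene of 9)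
Conditions: t-Bu2Si(OTf)2, 2,6-lutidine, CH2Cl2, 0 °C → reflux
Reagents that add atoms: di-tert-butylsilyl bis(trifluoromethanesulfonate), CC(C)(C)[Si](OS(=O)(=O)C(F)(F)F)(OS(=O)(=O)C(F)(F)F)C(C)(C)C
Why: Cyclic silylene formation from a cis-1,3-diol with a silyl bis-triflate; the secondary O3 is silylated first and the ring closes irreversibly onto the tertiary O5 in the 3,5-diaxial conformer, which ties both oxygens to one face of the ketone, whereas a C5 epimer cannot be bridged and is left behind.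

Step 8
Reactants: 10 (1S,5S)-3,3-di-tert-butyl-5,7,7-trimethyl-2,4-dioxa-3-silabicyclo[3.3.1]nonan-6-one; 11 (E)-3-methylpent-2-en-4-yn-1-ol
Product: 13 (2E)-5-[(1S,5S,6S)-3,3-di-tert-butyl-6-hydroxy-5,7,7-trimethyl-2,4-dioxa-3-silabicyclo[3.3.1]nonan-6-yl]-3-methylpent-2-en-4-yn-1-ol (C6 hydroxyl cis to O5 and O3), via dilithio enynol 12 (not isolated)
Conditions: 11 (3 equiv), n-BuLi (6 equiv), THF, −78 → 0 °C; then 10, −78 °C → rt; H2O
Reagents that add atoms: none
Why: Addition of a lithium acetylide to a non-enolisable ketone; the slim nucleophile enters anti to the O3–Si–O5 bridge and anti to the C5–O bond (axial attack on the locked ring), which sets C6 with its hydroxyl cis to O5 and O3.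

Step 9
Reactants: 13 (2E)-5-[(1S,5S,6S)-3,3-di-tert-butyl-6-hydroxy-5,7,7-trimethyl-2,4-dioxa-3-silabicyclo[3.3.1]nonan-6-yl]-3-methylpent-2-en-4-yn-1-ol
Product: 14 (2E,4E)-5-[(1S,5S,6R)-3,3-di-tert-butyl-6-hydroxy-5,7,7-trimethyl-2,4-dioxa-3-silabicyclo[3.3.1]nonan-6-yl]-3-methylpenta-2,4-dien-1-ol
Conditions: NaAlH2(OCH2CH2OMe)2, THF, 0 °C → rt; aq. KNaC4H4O6
Reagents that add atoms: none
Why: Hydroxyl-directed trans-hydroalumination of a propargylic alcohol, in which the C6 alkoxyaluminate delivers hydride within the molecule and protonolysis gives the 7E alkene while the 9E alkene stays (a shift of the silylene from O3 to O6 under the alkoxide conditions would be harmless, since all silicon is removed in step 19).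

Step 10
Reactants: 14 (2E,4E)-5-[(1S,5S,6R)-3,3-di-tert-butyl-6-hydroxy-5,7,7-trimethyl-2,4-dioxa-3-silabicyclo[3.3.1]nonan-6-yl]-3-methylpenta-2,4-dien-1-ol
Product: 16 {(2E,4E)-5-[(1S,5S,6R)-3,3-di-tert-butyl-6-hydroxy-5,7,7-trimethyl-2,4-dioxa-3-silabicyclo[3.3.1]nonan-6-yl]-3-methylpenta-2,4-dien-1-yl}triphenylphosphonium bromide, via allylic bromide 15 (not isolated)
Conditions: NBS, Me2S, CH2Cl2, −20 → 0 °C; then PPh3, EtOAc, rt
Reagents that add atoms: N-bromosuccinimide, O=C1CCC(=O)N1Br; triphenylphosphine, c1ccc(cc1)P(c1ccccc1)c1ccccc1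
Why: Corey–Kim bromination converts only the primary allylic alcohol into the bromide under neutral conditions without allylic shift, and SN2 quaternisation of PPh3 then gives the salt, so the acid-labile tertiary allylic C6 alcohol never meets a protic acid.

Step 11
Reactants: 17 (R)-α-ionone, (3E)-4-[(1R)-2,6,6-trimethylcyclohex-2-en-1-yl]but-3-en-2-one; 18 triethyl phosphonoacetate
Product: 20 ethyl (2E,4E)-3-methyl-5-[(1R)-2,6,6-trimethylcyclohex-2-en-1-yl]penta-2,4-dienoate, via sodium phosphonate anion 19 (not isolated)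
Conditions: 18, NaH, THF, 0 °C; then 17, 0 °C → rt
Reagents that add atoms: none
Why: Horner–Wadsworth–Emmons olefination of the methyl ketone should give mainly the 2E ester (the 2Z isomer is removed by chromatography), and the stabilised phosphonate anion is too weak a base to deprotonate C6′, so that centre is kept.

Step 12
Reactants: 20 ethyl (2E,4E)-3-methyl-5-[(1R)-2,6,6-trimethylcyclohex-2-en-1-yl]penta-2,4-dienoate
Product: 21 ethyl (2E,4E)-3-methyl-5-[(1R)-2,6,6-trimethyl-4-oxocyclohex-2-en-1-yl]penta-2,4-dienoate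
Conditions: t-BuOOH (decane), Mn(OAc)3·2H2O (10 mol%), 3 Å MS, EtOAc, rt
Reagents that add atoms: tert-butyl hydroperoxide, CC(C)(C)OO
Why: Radical allylic oxidation of a ring CH2 to the enone with an alkyl hydroperoxide and a manganese triacetate catalyst; C3′ is the only unhindered secondary allylic position, and the base-free medium preserves the C6′ centre, which is vinylogously acidic once the enone is present.

Step 13
Reactants: 21 ethyl (2E,4E)-3-methyl-5-[(1R)-2,6,6-trimethyl-4-oxocyclohex-2-en-1-yl]penta-2,4-dienoate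
Product: 22 ethyl (2E,4E)-5-[(1R,4R)-4-hydroxy-2,6,6-trimethylcyclohex-2-en-1-yl]-3-methylpenta-2,4-dienoate
Conditions: LiBH(sec-Bu)3 (1.1 equiv), THF, −78 °C; H2O
Reagents that add atoms: none
Why: 1,2-Reduction of a β-substituted cyclohexenone by a bulky borohydride, which should attack the ring carbonyl from the face away from the axial C1′ methyl group and so place the hydroxyl pseudo-axial and trans to the pseudo-axial C6′ side chain (3′R), the ester being inert at −78 °C.

Step 14
Reactants: 22 ethyl (2E,4E)-5-[(1R,4R)-4-hydroxy-2,6,6-trimethylcyclohex-2-en-1-yl]-3-methylpenta-2,4-dienoate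
Product: 23 ethyl (2E,4E)-5-[(1R,4R)-4-(tert-butyldimethylsilyloxy)-2,6,6-trimethylcyclohex-2-en-1-yl]-3-methylpenta-2,4-dienoate
Conditions: TBSCl, imidazole, DMF, rt
Reagents that add atoms: tert-butyldimethylsilyl chloride, CC(C)(C)[Si](C)(C)Cl
Why: Standard silylation; the ether shields the allylic C3′ hydroxyl during hydride reduction, bromination and ylide formation and leaves with fluoride at the end.

Step 15
Reactants: 23 ethyl (2E,4E)-5-[(1R,4R)-4-(tert-butyldimethylsilyloxy)-2,6,6-trimethylcyclohex-2-en-1-yl]-3-methylpenta-2,4-dienoate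
Product: 24 (2E,4E)-5-[(1R,4R)-4-(tert-butyldimethylsilyloxy)-2,6,6-trimethylcyclohex-2-en-1-yl]-3-methylpenta-2,4-dien-1-ol
Conditions: i-Bu2AlH (2.2 equiv), CH2Cl2, −78 °C; aq. KNaC4H4O6
Reagents that add atoms: none
Why: Hydride reduction of a conjugated ester to the allylic alcohol by excess i-Bu2AlH at low temperature, which touches neither the silyl ether nor the diene.

Step 16
Reactants: 24 (2E,4E)-5-[(1R,4R)-4-(tert-butyldimethylsilyloxy)-2,6,6-trimethylcyclohex-2-en-1-yl]-3-methylpenta-2,4-dien-1-ol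
Product: 26 {(2E,4E)-5-[(1R,4R)-4-(tert-butyldimethylsilyloxy)-2,6,6-trimethylcyclohex-2-en-1-yl]-3-methylpenta-2,4-dien-1-yl}triphenylphosphonium bromide, via allylic bromide 25 (not isolated)
Conditions: NBS, Me2S, CH2Cl2, −20 → 0 °C; then PPh3, EtOAc, rt
Reagents that add atoms: N-bromosuccinimide, O=C1CCC(=O)N1Br; triphenylphosphine, c1ccc(cc1)P(c1ccccc1)c1ccccc1
Why: Corey–Kim bromination followed by SN2 quaternisation of PPh3 gives the salt without protic acid, which the allylic C3′ silyl ether would not tolerate.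

Step 17
Reactants: 26 the ε-ring C15 phosphonium bromide; 27 (2E,4E,6E)-2,7-dimethylocta-2,4,6-trienedial (2.5 equiv)
Product: 29 (3R,6R)-3-(tert-butyldimethylsilyloxy)-12′-apo-ε-caroten-12′-al, that is (2E,4E,6E,8E,10E,12E)-13-[(1R,4R)-4-(tert-butyldimethylsilyloxy)-2,6,6-trimethylcyclohex-2-en-1-yl]-2,7,11-trimethyltrideca-2,4,6,8,10,12-hexaenal, via phosphorus ylide 28 (not isolated)
Conditions: 1,2-epoxybutane, EtOH, 70 °C
Reagents that add atoms: none
Why: Wittig olefination of one formyl group of the symmetrical dialdehyde, taken in excess so that the ylide, released slowly by the epoxide-derived alkoxide, meets unreacted dialdehyde; the new C11′=C12′ bond forms as an E/Z mixture that equilibrates to all-E on heating.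

Step 18
Reactants: 16 the triol-ring C15 phosphonium bromide; 29 (3R,6R)-3-(tert-butyldimethylsilyloxy)-12′-apo-ε-caroten-12′-al
Product: 31 (3S,5S,6R,3′R,6′R)-3′-O-(tert-butyldimethylsilyl)-3,5-O-(di-tert-butylsilanediyl)-5,6-dihydro-β,ε-carotene-3,5,6,3′-tetrol, via phosphorus ylide 30 (not isolated)
Conditions: 1,2-epoxybutane, EtOH, 70 °C, dark, argon
Reagents that add atoms: none
Why: Wittig olefination forming C11=C12 under near-neutral conditions that the free tertiary C6 hydroxyl tolerates, the heating in the same solvent equilibrating the hindered 11Z isomer to the all-E polyene.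

Step 19
Reactants: 31 the doubly silyl-protected carotenoid
Product: 32 (3S,5S,6R,3′R,6′R)-5,6-dihydro-β,ε-carotene-3,5,6,3′-tetrol (5,6-dihydroxylutein)
Conditions: Bu4NF, AcOH, THF, 0 °C → rt, dark
Reagents that add atoms: none
Why: Fluoride cleaves all three Si–O bonds (silylene and silyl ether) under buffered, non-acidic conditions, as is needed because the tertiary allylic C6 alcohol and the allylic C3′ alcohol ionise in acid; no stereocentre is touched.

Compound list
1 | methyl 3,3-dimethylpent-4-enoate | COC(=O)CC(C)(C)C=C | starting material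
2 | 3,3-dimethylpent-4-enal | O=CCC(C)(C)C=C | intermediate
3 | tributyl(2-methylprop-2-en-1-yl)stannane | CC(=C)C[Sn](CCCC)(CCCC)CCCC | starting material
4 | (4R)-2,6,6-trimethylocta-1,7-dien-4-ol | C=CC(C)(C)C[C@H](O)CC(C)=C | intermediate
5 | (4R)-4-(tert-butyldimethylsilyloxy)-2,6,6-trimethylocta-1,7-diene | C=CC(C)(C)C[C@H](O[Si](C)(C)C(C)(C)C)CC(C)=C | intermediate
6 | bis-ozonide (bis-1,2,4-trioxolane) of 5, trioxolane centres undefined | C1OOC(O1)C(C)(C)C[C@H](O[Si](C)(C)C(C)(C)C)CC2(C)OCOO2 | intermediate (not isolated)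
7 | (4S)-4-(tert-butyldimethylsilyloxy)-2,2-dimethyl-6-oxoheptanal | O=CC(C)(C)C[C@H](O[Si](C)(C)C(C)(C)C)CC(C)=O | intermediate
8 | (4S,6S)-4-(tert-butyldimethylsilyloxy)-6-hydroxy-2,2,6-trimethylcyclohexan-1-one | O=C1C(C)(C)C[C@H](O[Si](C)(C)C(C)(C)C)C[C@]1(C)O | intermediate
9 | (4S,6S)-4,6-dihydroxy-2,2,6-trimethylcyclohexan-1-one | O=C1C(C)(C)C[C@H](O)C[C@]1(C)O | intermediate
10 | (1S,5S)-3,3-di-tert-butyl-5,7,7-trimethyl-2,4-dioxa-3-silabicyclo[3.3.1]nonan-6-one | O=C1C(C)(C)C[C@H]2C[C@]1(C)O[Si](C(C)(C)C)(C(C)(C)C)O2 | intermediate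
11 | (E)-3-methylpent-2-en-4-yn-1-ol | C#C/C(C)=C/CO | starting material
12 | dilithio derivative of 11 (lithium acetylide, lithium alkoxide) | [Li]C#C/C(C)=C/CO[Li] | intermediate (not isolated)
13 | (2E)-5-[(1S,5S,6S)-3,3-di-tert-butyl-6-hydroxy-5,7,7-trimethyl-2,4-dioxa-3-silabicyclo[3.3.1]nonan-6-yl]-3-methylpent-2-en-4-yn-1-ol | OC/C=C(C)/C#C[C@@]1(O)C(C)(C)C[C@H]2C[C@]1(C)O[Si](C(C)(C)C)(C(C)(C)C)O2 | intermediate
14 | (2E,4E)-5-[(1S,5S,6R)-3,3-di-tert-butyl-6-hydroxy-5,7,7-trimethyl-2,4-dioxa-3-silabicyclo[3.3.1]nonan-6-yl]-3-methylpenta-2,4-dien-1-ol | OC/C=C(C)/C=C/[C@@]1(O)C(C)(C)C[C@H]2C[C@]1(C)O[Si](C(C)(C)C)(C(C)(C)C)O2 | intermediate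
15 | allylic bromide from 14 (C11 bromide) | BrC/C=C(C)/C=C/[C@@]1(O)C(C)(C)C[C@H]2C[C@]1(C)O[Si](C(C)(C)C)(C(C)(C)C)O2 | intermediate (not isolated)
16 | {(2E,4E)-5-[(1S,5S,6R)-3,3-di-tert-butyl-6-hydroxy-5,7,7-trimethyl-2,4-dioxa-3-silabicyclo[3.3.1]nonan-6-yl]-3-methylpenta-2,4-dien-1-yl}triphenylphosphonium bromide | [Br-].c1ccccc1[P+](c1ccccc1)(c1ccccc1)C/C=C(C)/C=C/[C@@]1(O)C(C)(C)C[C@H]2C[C@]1(C)O[Si](C(C)(C)C)(C(C)(C)C)O2 | intermediate
17 | (R)-α-ionone | CC1=CCCC(C)(C)[C@H]1/C=C/C(C)=O | starting material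
18 | triethyl phosphonoacetate | CCOC(=O)CP(=O)(OCC)OCC | starting material
19 | sodium salt of 18 (phosphonate carbanion) | [Na+].CCOC(=O)[CH-]P(=O)(OCC)OCC | intermediate (not isolated)
20 | ethyl (2E,4E)-3-methyl-5-[(1R)-2,6,6-trimethylcyclohex-2-en-1-yl]penta-2,4-dienoate | CC1=CCCC(C)(C)[C@H]1/C=C/C(C)=C/C(=O)OCC | intermediate
21 | ethyl (2E,4E)-3-methyl-5-[(1R)-2,6,6-trimethyl-4-oxocyclohex-2-en-1-yl]penta-2,4-dienoate | CC1=CC(=O)CC(C)(C)[C@H]1/C=C/C(C)=C/C(=O)OCC | intermediate
22 | ethyl (2E,4E)-5-[(1R,4R)-4-hydroxy-2,6,6-trimethylcyclohex-2-en-1-yl]-3-methylpenta-2,4-dienoate | CC1=C[C@H](O)CC(C)(C)[C@H]1/C=C/C(C)=C/C(=O)OCC | intermediate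
23 | ethyl (2E,4E)-5-[(1R,4R)-4-(tert-butyldimethylsilyloxy)-2,6,6-trimethylcyclohex-2-en-1-yl]-3-methylpenta-2,4-dienoate | CC1=C[C@H](O[Si](C)(C)C(C)(C)C)CC(C)(C)[C@H]1/C=C/C(C)=C/C(=O)OCC | intermediate
24 | (2E,4E)-5-[(1R,4R)-4-(tert-butyldimethylsilyloxy)-2,6,6-trimethylcyclohex-2-en-1-yl]-3-methylpenta-2,4-dien-1-ol | CC1=C[C@H](O[Si](C)(C)C(C)(C)C)CC(C)(C)[C@H]1/C=C/C(C)=C/CO | intermediate
25 | allylic bromide from 24 | CC1=C[C@H](O[Si](C)(C)C(C)(C)C)CC(C)(C)[C@H]1/C=C/C(C)=C/CBr | intermediate (not isolated)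
26 | {(2E,4E)-5-[(1R,4R)-4-(tert-butyldimethylsilyloxy)-2,6,6-trimethylcyclohex-2-en-1-yl]-3-methylpenta-2,4-dien-1-yl}triphenylphosphonium bromide | CC1=C[C@H](O[Si](C)(C)C(C)(C)C)CC(C)(C)[C@H]1/C=C/C(C)=C/C[P+](c1ccccc1)(c1ccccc1)c1ccccc1.[Br-] | intermediate
27 | (2E,4E,6E)-2,7-dimethylocta-2,4,6-trienedial | O=C/C(C)=C/C=C/C=C(C)/C=O | starting material
28 | phosphorus ylide from 26 | CC1=C[C@H](O[Si](C)(C)C(C)(C)C)CC(C)(C)[C@H]1/C=C/C(C)=C/C=P(c1ccccc1)(c1ccccc1)c1ccccc1 | intermediate (not isolated)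
29 | (3R,6R)-3-(tert-butyldimethylsilyloxy)-12′-apo-ε-caroten-12′-al | CC1=C[C@H](O[Si](C)(C)C(C)(C)C)CC(C)(C)[C@H]1/C=C/C(C)=C/C=C/C(C)=C/C=C/C=C(C)/C=O | intermediate
30 | phosphorus ylide from 16 | c1ccccc1P(c1ccccc1)(c1ccccc1)=C/C=C(C)/C=C/[C@@]1(O)C(C)(C)C[C@H]2C[C@]1(C)O[Si](C(C)(C)C)(C(C)(C)C)O2 | intermediate (not isolated)
31 | (3S,5S,6R,3′R,6′R)-3′-O-(tert-butyldimethylsilyl)-3,5-O-(di-tert-butylsilanediyl)-5,6-dihydro-β,ε-carotene-3,5,6,3′-tetrol | CC1=C[C@H](O[Si](C)(C)C(C)(C)C)CC(C)(C)[C@H]1/C=C/C(C)=C/C=C/C(C)=C/C=C/C=C(C)/C=C/C=C(C)/C=C/[C@@]1(O)C(C)(C)C[C@H]2C[C@]1(C)O[Si](C(C)(C)C)(C(C)(C)C)O2 | intermediate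
32 | (3S,5S,6R,3′R,6′R)-5,6-dihydro-β,ε-carotene-3,5,6,3′-tetrol (5,6-dihydroxylutein) | CC1=C[C@H](O)CC(C)(C)[C@H]1/C=C/C(C)=C/C=C/C(C)=C/C=C/C=C(C)/C=C/C=C(C)/C=C/[C@@]1(O)C(C)(C)C[C@H](O)C[C@]1(C)O | target

Total step count: 19. Longest linear sequence: 12 steps (steps 1–10, 18 and 19); the ε-ring branch (steps 11–17) joins at step 18.

Steps most likely to fail

Step 5. The acyl-anion equivalent may form too slowly at the α-quaternary aldehyde, so that enolate chemistry of the ketone (aldol, loss of the silyloxy group) takes over; catalyst control over the ketone face may also be incomplete against the bias of the substrate. The fallback sets out from 7 and uses a known ketyl–carbonyl (pinacol) cyclisation with SmI2 (t-BuOH, THF, −78 → 0 °C), which forms the same C5–C6 bond and closes the same ring. It should give the cis-1,2-diol (1S,2R,5S)-5-(tert-butyldimethylsilyloxy)-1,3,3-trimethylcyclohexane-1,2-diol F1, the C5 epimers being separated by chromatography. Oxidation of its secondary carbinol with 2-iodoxybenzoic acid in DMSO, which spares the tertiary alcohol and does not cleave the diol, comes back to the route at 8.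

Step 8. The aggregated dilithio enynol may add sluggishly to a carbonyl flanked by two fully substituted carbons, or facial control may erode if the bridged ring does not hold the expected shape. The fallback sets out from 10 and adds the smallest acetylide as its cerium reagent (HC≡CMgBr, CeCl3, THF, −78 °C) to give (1S,5S,6S)-3,3-di-tert-butyl-6-ethynyl-5,7,7-trimethyl-2,4-dioxa-3-silabicyclo[3.3.1]nonan-6-ol F2. The C8–C9 bond is then made by Sonogashira coupling with (E)-3-iodobut-2-en-1-ol (Pd(PPh3)4, zerovalent palladium, CuI, i-Pr2NH, THF, rt), which comes back to the route at 13.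

Step 12. Hydrogen abstraction may be unselective (C6′ methine, ring methyl) and the radical oxidation may run on past the enone. The fallback sets out from 20 and reaches the enone by ionic steps:
- Epoxidation with mCPBA (CH2Cl2, 0 °C) should touch only the electron-rich ring alkene and give ethyl (2E,4E)-5-(2,3-epoxy-2,6,6-trimethylcyclohexyl)-3-methylpenta-2,4-dienoate F3; either epoxide face serves, since both centres are erased later.
- Sodium phenylselenide (PhSeSePh, NaBH4, EtOH) opens the epoxide at C4′ to ethyl (2E,4E)-5-[2-hydroxy-2,6,6-trimethyl-3-(phenylselanyl)cyclohexyl]-3-methylpenta-2,4-dienoate F4.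
- H2O2 in the same flask oxidises F4 and the selenoxide eliminates to the tertiary allylic alcohol ethyl (2E,4E)-5-(2-hydroxy-2,6,6-trimethylcyclohex-3-en-1-yl)-3-methylpenta-2,4-dienoate F5.
- Oxidative 1,3-transposition with pyridinium chlorochromate, (C5H5NH)[CrO3Cl], in CH2Cl2 comes back to the route at 21.

Further compounds
F1 | step 5 | (1S,2R,5S)-5-(tert-butyldimethylsilyloxy)-1,3,3-trimethylcyclohexane-1,2-diol | O[C@@H]1C(C)(C)C[C@H](O[Si](C)(C)C(C)(C)C)C[C@]1(C)O
F2 | step 8 | (1S,5S,6S)-3,3-di-tert-butyl-6-ethynyl-5,7,7-trimethyl-2,4-dioxa-3-silabicyclo[3.3.1]nonan-6-ol | C#C[C@@]1(O)C(C)(C)C[C@H]2C[C@]1(C)O[Si](C(C)(C)C)(C(C)(C)C)O2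
F3 | step 12 | ethyl (2E,4E)-5-(2,3-epoxy-2,6,6-trimethylcyclohexyl)-3-methylpenta-2,4-dienoate (C6′ as in 20, epoxide face undefined) | CC12OC1CCC(C)(C)[C@H]2/C=C/C(C)=C/C(=O)OCC
F4 | step 12 | ethyl (2E,4E)-5-[2-hydroxy-2,6,6-trimethyl-3-(phenylselanyl)cyclohexyl]-3-methylpenta-2,4-dienoate (C6′ as in 20) | CC1(O)C([Se]c2ccccc2)CCC(C)(C)[C@H]1/C=C/C(C)=C/C(=O)OCC
F5 | step 12 | ethyl (2E,4E)-5-(2-hydroxy-2,6,6-trimethylcyclohex-3-en-1-yl)-3-methylpenta-2,4-dienoate (C6′ as in 20) | CC1(O)C=CCC(C)(C)[C@H]1/C=C/C(C)=C/C(=O)OCC
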